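**Retrosynthetic overview**
- The ester C–O bond and the cinnamate C=C bond are cut together. The target comes from (R)-marmin, 4-(geranyloxy)-2-hydroxybenzaldehyde and a two-carbon ketenylidene phosphorane linchpin (acylation, then Wittig, in one pot).
- (R)-Marmin is cut at C4'–C5' and at C1'–O into a C5 epoxy alcohol, isoprene and umbelliferone; both bonds form in one blue-light palladium/iodide three-component step.
- The epoxy alcohol comes from methyl (R)-glycidate and two equivalents of methyl Grignard reagent; the only stereocentre is bought here and is never a reaction site.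
- The aldehyde comes from 2,4-dihydroxybenzaldehyde and geranyl bromide by 4-O-selective alkylation.
- No ring is built: the coumarin and the benzene ring are bought, and the bought oxirane is opened in the key step.

Assumption: methyl (R)-glycidate (the enantiomer that derives from L-serine) is taken as a purchasable, inexpensive chiral building block.

**Step 1**
Reactants: 1 methyl (R)-glycidate
Product: 3 (R)-2-(oxiran-2-yl)propan-2-ol, via (R)-acetyloxirane 2 (not isolated)
Conditions: MeMgCl (2.2 equiv), THF, −78 → −30 °C, 2 h; cold sat. aq NH4Cl; Et2O extraction, careful distillation (volatile, water-soluble)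
Reagents that add atoms: methylmagnesium chloride, C[Mg]Cl
Why: Double Grignard addition to the ester (through the very electrophilic α-epoxy ketone 2) is far faster at low temperature than oxirane opening, and the stereocentre bought in 1 is not a reaction site, so it is carried through unchanged.

**Step 2**
Reactants: 3 (R)-2-(oxiran-2-yl)propan-2-ol, 4 isoprene, 5 umbelliferone
Product: 7 (R)-marmin, via iodohydrin 6 (not isolated)
Conditions: Pd(PPh3)4 (5 mol %), LiI (30 mol %), 4 (5 equiv), 5 (1.3 equiv), degassed 1,4-dioxane/DMA 4:1, blue LEDs (450 nm), 30 °C, 24 h, sealed tube, no base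
Reagents that add atoms: none
Why: Proposed new method: an iodide-cocatalysed, light-driven palladium three-component ring-opening 1,4-carboetherification of a diene, in which LiI and the acidic phenol 5 (pKa about 7.8) reversibly open the oxirane of 3 at its CH2 to iodohydrin 6 plus lithium coumarin-7-olate; photoexcited zerovalent palladium abstracts iodine from 6 to give monovalent palladium iodide and a primary β-hydroxyalkyl radical, which adds to C1 of s-trans isoprene; the allyl radical recombines with monovalent palladium to a divalent π-allylpalladium iodide, which the phenoxide attacks at its unsubstituted terminus (Tsuji–Trost) to give the (E)-allyl aryl ether while returning zerovalent palladium and iodide, so the equation has no co-product; the C6' stereocentre is the untouched carbinol carbon of 3 because the radical sits on the neighbouring CH2; the closest known reaction type is the visible-light palladium-catalysed interrupted radical-Heck/allylic-substitution of 1,3-dienes with unactivated alkyl halides and nucleophiles, joined to the LiI opening of epoxides to iodohydrins, and what is new is the epoxide as latent radical source under catalytic iodide, the base-free redox-neutral balance, and the unprotected diol.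

**Step 3**
Reactants: 8 2,4-dihydroxybenzaldehyde, 9 geranyl bromide
Product: 10 4-(geranyloxy)-2-hydroxybenzaldehyde
Conditions: KHCO3 (1.5 equiv), MeCN, 60 °C, 12 h
Reagents that add atoms: none
Why: Williamson ether synthesis in which the weak base ionises only the 4-OH (the 2-OH is locked in a hydrogen bond to the aldehyde), and SN2 at the primary allylic bromide keeps the (E)-alkene.

**Step 4**
Reactants: 7 (R)-marmin, 10 4-(geranyloxy)-2-hydroxybenzaldehyde
Product: 12 target ester CNP0360403.1, via phosphorane ester 11 (not isolated)
Conditions: Ph3P=C=C=O (1.1 equiv), toluene, 80 °C, 6 h; then 10 (1.2 equiv), 80 °C, 12 h, amber glassware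
Reagents that add atoms: (triphenylphosphoranylidene)ketene (Bestmann ylide), O=C=C=P(c1ccccc1)(c1ccccc1)c1ccccc1
Why: Bestmann ketenylidene esterification followed by Wittig olefination: the secondary hydroxyl of 7 adds across the cumulated ylide much faster than the tertiary one, with retention at C6' because its C–O bond is never broken, and the resulting ester-stabilised ylide 11 reacts with salicylaldehyde 10 to give the (E)-2-hydroxycinnamate, which cannot lactonise.

**Compound list**
1 | methyl (R)-glycidate, methyl (2R)-oxirane-2-carboxylate | COC(=O)[C@H]1CO1 | starting material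
2 | (R)-acetyloxirane, 1-[(2R)-oxiran-2-yl]ethan-1-one | CC(=O)[C@H]1CO1 | intermediate (not isolated)
3 | (R)-2-(oxiran-2-yl)propan-2-ol | CC(C)(O)[C@H]1CO1 | intermediate
4 | isoprene, 2-methylbuta-1,3-diene | C=CC(C)=C | starting material
5 | umbelliferone, 7-hydroxy-2H-chromen-2-one | O=c1ccc2ccc(O)cc2o1 | starting material
6 | iodohydrin, (S)-1-iodo-3-methylbutane-2,3-diol | CC(C)(O)[C@H](O)CI | intermediate (not isolated)
7 | (R)-marmin, 7-{[(2E,6R)-6,7-dihydroxy-3,7-dimethyloct-2-en-1-yl]oxy}-2H-chromen-2-one | CC(C)(O)[C@H](O)CC/C(C)=C/COc1ccc2ccc(=O)oc2c1 | intermediate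
8 | 2,4-dihydroxybenzaldehyde | O=Cc1ccc(O)cc1O | starting material
9 | geranyl bromide, (2E)-1-bromo-3,7-dimethylocta-2,6-diene | CC(C)=CCC/C(C)=C/CBr | starting material
10 | 4-{[(2E)-3,7-dimethylocta-2,6-dien-1-yl]oxy}-2-hydroxybenzaldehyde | CC(C)=CCC/C(C)=C/COc1ccc(C=O)c(O)c1 | intermediate
11 | phosphorane ester, (3R,6E)-2-hydroxy-2,6-dimethyl-8-[(2-oxo-2H-chromen-7-yl)oxy]oct-6-en-3-yl (triphenylphosphoranylidene)acetate | CC(C)(O)[C@@H](CC/C(C)=C/COc1ccc2ccc(=O)oc2c1)OC(=O)C=P(c1ccccc1)(c1ccccc1)c1ccccc1 | intermediate (not isolated)
12 | (3R,6E)-2-hydroxy-2,6-dimethyl-8-[(2-oxo-2H-chromen-7-yl)oxy]oct-6-en-3-yl (2E)-3-(4-{[(2E)-3,7-dimethylocta-2,6-dien-1-yl]oxy}-2-hydroxyphenyl)prop-2-enoate | CC(C)=CCC/C(C)=C/COc1ccc(/C=C/C(=O)O[C@H](CC/C(C)=C/COc2ccc3ccc(=O)oc3c2)C(C)(C)O)c(O)c1 | target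

**Totals**
Total step count: 4. Longest linear sequence: 3 steps (1 → 3 → 7 → 12); step 3 is a one-step side branch.

**Steps most likely to fail**

Step 2 (the new three-component step) is the main risk.
- Radical attack at C4 of isoprene would give the regioisomer with the methyl group on C2'. I expect C1 attack to be favoured by roughly 4:1 or better; this is an estimate, and the isomers would have to be separated (7 is crystalline).
- The free C6' hydroxyl could close onto the π-allyl intermediate to give a vinyl tetrahydrofuran.
- The phenoxide could open the epoxide directly.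
- The palladium–alkyl species could undergo β-hydroxy elimination.

Fallback with known chemistry, setting out from 3 and coming back at 7: 3 is opened at its terminal carbon with propargylmagnesium bromide (Et2O, −78 → 0 °C) to give (R)-2-methylhept-6-yne-2,3-diol F1. Negishi carboalumination of F1 (Me3Al 5 equiv, Cp2ZrCl2 0.3 equiv, CH2Cl2, 23 °C; then n-BuLi and paraformaldehyde in THF) fixes the (E)-trisubstituted alkene by syn addition and gives (2E,6R)-3,7-dimethyloct-2-ene-1,6,7-triol F2. Mitsunobu etherification of the primary allylic hydroxyl of F2 with 5 (PPh3, DIAD, THF, 0 °C) then gives 7.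

Step 4 is the second risk.
- The ylide may add slowly to the hindered secondary hydroxyl, or partly to the tertiary one.
- Any (Z)-cinnamate lactonises to auraptene and releases 7.
- The product is light-sensitive for the same reason, so it must be kept dark.

Fallback, setting out from 7 and coming back at 12: Steglich esterification of 7 with diethylphosphonoacetic acid (DCC, cat. DMAP, CH2Cl2, 0 → 23 °C) gives (R)-marmin 6'-O-(diethoxyphosphoryl)acetate F3. Horner–Wadsworth–Emmons olefination of F3 with 10 under Masamune–Roush conditions (LiCl, DBU 2.2 equiv, MeCN, 23 °C, dark) gives 12.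

Step 1 is the third risk.
- Halide or Grignard opening of the oxirane may compete with ester addition.
- Product 3 is small, volatile and water-soluble, so isolation losses are likely.

Fallback, setting out from 1 and coming back at 3: the oxirane of 1 is first masked by opening at C3 with LiCl/AcOH (THF, 23 °C) to give methyl (S)-3-chloro-2-hydroxypropanoate F4. MeMgCl (3.5 equiv, THF, −40 → 0 °C) converts F4 into the non-volatile (S)-1-chloro-3-methylbutane-2,3-diol F5. Ring closure of F5 (K2CO3, MeOH, 0 °C) returns 3. The stereocentre is not touched in any of the three operations; its descriptor changes only because the substituent priorities change.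

**Further compounds**
F1 | step 2 | (R)-2-methylhept-6-yne-2,3-diol | CC(C)(O)[C@H](O)CCC#C
F2 | step 2 | (2E,6R)-3,7-dimethyloct-2-ene-1,6,7-triol | CC(C)(O)[C@H](O)CC/C(C)=C/CO
F3 | step 4 | (3R,6E)-2-hydroxy-2,6-dimethyl-8-[(2-oxo-2H-chromen-7-yl)oxy]oct-6-en-3-yl 2-(diethoxyphosphoryl)acetate | CCOP(=O)(OCC)CC(=O)O[C@H](CC/C(C)=C/COc1ccc2ccc(=O)oc2c1)C(C)(C)O
F4 | step 1 | methyl (S)-3-chloro-2-hydroxypropanoate | COC(=O)[C@H](O)CCl
F5 | step 1 | (S)-1-chloro-3-methylbutane-2,3-diol | CC(C)(O)[C@H](O)CCl
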